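**Retrosynthetic overview**

1. The target is prostaglandin E2 1,15-lactone 11-acetate. The last disconnections are the O11 acetate and the C1–O15 ester bond of the 13-membered lactone, which lead back to seco acid 25 (O11 as a silyl ether, O15 freed from a PMB ether).
2. The strategy rests on one feature: the C9 ketone and the (Z)-C5=C6 alkene flank C8–C7. At the alkyne level this is the 4-ynone C9(=O)–C8–C7–C6≡C5, which is what fragmentation of an epoxidised cyclopentenone (ring B: C5, C6, C7, C8, C9) leaves behind when ring B is fused at C8–C9 to the cyclopentane (ring A: C8–C12).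
3. Rings A and B are formed together by an intramolecular Pauson–Khand reaction of 1,6-enyne 17 (C5≡C9 alkyne, C8=C7 vinyl, CO as C6; bonds C8–C9, C6–C7, C5–C6). Ring B is then opened by enone epoxidation and Eschenmoser–Tanabe fragmentation (C5–C9 cleaved).
4. Enyne 17 comes from terminal epoxide 13 and the acetylide of dilithiated hex-5-ynoic acid (C9–C10). C11 and C12 come from Sharpless epoxidation of dienol 7 and a C12-selective alkynylalane opening, the ethynyl group later being reduced to the C8=C7 vinyl group. Dienol 7 comes from (S)-oct-1-yn-3-ol and propargyl alcohol.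
5. Ring order: rings A and B (step 11), ring B opened (step 13), macrolactone (step 17).

Key step: step 11

Assumption: all intermediates carry prostanoic acid numbering (C1 carboxyl to C20), and the target is taken as the (8R,11R,12R,15S)-5Z,13E isomer that the SMILES encodes.

**Route**

Step 1
Reactants: 1 (S)-oct-1-yn-3-ol
Product: 2 (S)-3-[(4-methoxybenzyl)oxy]oct-1-yne
Conditions: NaH, 4-methoxybenzyl chloride, Bu4NI (cat.), THF/DMF, 0 °C → rt
Reagents that add atoms: 4-methoxybenzyl chloride, COc1ccc(CCl)cc1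
Why: Williamson etherification of the secondary propargylic alkoxide should give a PMB ether at O15 that is orthogonal to the later O11 silyl ether, without touching the C15 stereocentre.

Step 2
Reactants: 2 (S)-3-[(4-methoxybenzyl)oxy]oct-1-yne
Product: 4 (S,E)-1-iodo-3-[(4-methoxybenzyl)oxy]oct-1-ene, via alkenylzirconocene chloride 3 (not isolated)
Conditions: Cp2Zr(H)Cl, THF, rt; then I2, THF, 0 °C
Reagents that add atoms: iodine, II
Why: Hydrozirconation of the terminal alkyne is syn and places zirconium on the terminal carbon, and iodinolysis of the C–Zr bond is stereoretentive, so the (E)-alkenyl iodide (C13=C14) should form cleanly.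

Step 3
Reactants: 4 (S,E)-1-iodo-3-[(4-methoxybenzyl)oxy]oct-1-ene; 5 prop-2-yn-1-ol
Product: 6 (4E,6S)-6-[(4-methoxybenzyl)oxy]undec-4-en-2-yn-1-ol
Conditions: PdCl2(PPh3)2 (cat.), CuI (cat.), Et3N, THF, rt
Reagents that add atoms: prop-2-yn-1-ol, OCC#C
Why: Sonogashira coupling of an alkenyl iodide with a terminal alkyne forms the C12–C13 bond with retention of the E geometry and tolerates the free primary alcohol.

Step 4
Reactants: 6 (4E,6S)-6-[(4-methoxybenzyl)oxy]undec-4-en-2-yn-1-ol
Product: 7 (2E,4E,6S)-6-[(4-methoxybenzyl)oxy]undeca-2,4-dien-1-ol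
Conditions: NaAlH2(OCH2CH2OMe)2, THF, 0 °C → rt; aq. KNaC4H4O6 work-up
Reagents that add atoms: none
Why: Alkoxide-directed trans-hydroalumination of the propargylic alcohol followed by protonolysis should give the (E)-allylic alcohol (C11=C12) and leave the existing alkene and the PMB ether untouched.

Step 5
Reactants: 7 (2E,4E,6S)-6-[(4-methoxybenzyl)oxy]undeca-2,4-dien-1-ol
Product: 8 [(2R,3R)-3-[(1E,3S)-3-[(4-methoxybenzyl)oxy]oct-1-en-1-yl]oxiran-2-yl]methanol
Conditions: Ti(OiPr)4 (cat.), D-(−)-diisopropyl tartrate (cat.), t-BuOOH, 4 Å molecular sieves, CH2Cl2, −20 °C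
Reagents that add atoms: tert-butyl hydroperoxide, CC(C)(C)OO
Why: Sharpless asymmetric epoxidation acts only on the alkene next to the free hydroxyl (C11=C12), and the D-(−)-tartrate ligand should deliver oxygen to the face that gives the (2R,3R)-epoxide (the mirror image of the (2S,3S) outcome of L-(+)-tartrate with E-allylic alcohols), so C11 and C12 are set by reagent control.

Step 6
Reactants: 8 [(2R,3R)-3-[(1E,3S)-3-[(4-methoxybenzyl)oxy]oct-1-en-1-yl]oxiran-2-yl]methanol; 9 ethynyltrimethylsilane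
Product: 10 (2S,3R,4E,6S)-6-[(4-methoxybenzyl)oxy]-3-[(trimethylsilyl)ethynyl]undec-4-ene-1,2-diol
Conditions: 9, n-BuLi, toluene, 0 °C; Et2AlCl; then 8, toluene, 0 °C → rt; aq. KNaC4H4O6 work-up
Reagents that add atoms: ethynyltrimethylsilane, C#C[Si](C)(C)C, delivered as diethyl[(trimethylsilyl)ethynyl]aluminium, CC[Al](CC)C#C[Si](C)(C)C
Why: Alkynylalane opening of a 2,3-epoxy alcohol delivers the alkynyl group from the aluminium alkoxide to C3 (here C12, which is also the allylic epoxide carbon) with inversion, which fixes C12 and leaves the C11 carbinol with its configuration; a σ-alkynylalane is chosen because alkenylcopper reagents would attack the vinyl epoxide in the SN2′ sense at C14.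

Step 7
Reactants: 10 (2S,3R,4E,6S)-6-[(4-methoxybenzyl)oxy]-3-[(trimethylsilyl)ethynyl]undec-4-ene-1,2-diol
Product: 12 (S)-2-[(3R,4E,6S)-6-[(4-methoxybenzyl)oxy]undec-4-en-1-yn-3-yl]oxirane, via primary tosylate 11 (not isolated)
Conditions: TsCl, Bu2SnO (cat.), Et3N, CH2Cl2, 0 °C → rt; then K2CO3, MeOH, rt
Reagents that add atoms: none
Why: Tin-catalysed sulfonylation selects the primary hydroxyl of the 1,2-diol through the stannylene acetal, and K2CO3 in MeOH then closes the C10–C11 epoxide by intramolecular Williamson displacement (the C11–O bond is not broken, so C11 is retained) and removes the alkynyl silyl group by methanolysis.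

Step 8
Reactants: 12 (S)-2-[(3R,4E,6S)-6-[(4-methoxybenzyl)oxy]undec-4-en-1-yn-3-yl]oxirane
Product: 13 (S)-2-[(3S,4E,6S)-6-[(4-methoxybenzyl)oxy]undeca-1,4-dien-3-yl]oxirane
Conditions: H2 (1 atm), Pd/CaCO3 poisoned with Pb(OAc)2, quinoline, EtOAc, rt
Reagents that add atoms: none
Why: Lindlar semihydrogenation should reduce the terminal alkyne to the C8=C7 vinyl group much faster than it touches the E-disubstituted alkene, the epoxide or the benzylic ether.

Step 9
Reactants: 13 (S)-2-[(3S,4E,6S)-6-[(4-methoxybenzyl)oxy]undeca-1,4-dien-3-yl]oxirane; 14 hex-5-ynoic acid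
Product: 16 methyl (8R,9S,10E,12S)-9-ethenyl-8-hydroxy-12-[(4-methoxybenzyl)oxy]heptadec-10-en-5-ynoate, via hydroxy acid 15 (not isolated)
Conditions: 14, n-BuLi (2 equiv per acid), THF/DMPU, −78 → 0 °C; then 13, 0 °C → rt; dilute HCl work-up; then Me3SiCHN2, MeOH/toluene, 0 °C
Reagents that add atoms: hex-5-ynoic acid, C#CCCCC(=O)O; (trimethylsilyl)diazomethane, C[Si](C)(C)C=[N+]=[N-]
Why: The acetylide of the dilithiated acid (the carboxylate shields C1 from nucleophilic attack and from enolisation, which an ester would not) opens the terminal epoxide by SN2 at unhindered C10 to form the C9–C10 bond, and the diazoalkane then methylates only the carboxylic acid.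

Step 10
Reactants: 16 methyl (8R,9S,10E,12S)-9-ethenyl-8-hydroxy-12-[(4-methoxybenzyl)oxy]heptadec-10-en-5-ynoate
Product: 17 methyl (8R,9S,10E,12S)-8-[(tert-butyldimethylsilyl)oxy]-9-ethenyl-12-[(4-methoxybenzyl)oxy]heptadec-10-en-5-ynoate (1,6-enyne; prostanoid numbering 11R,12S,15S)
Conditions: TBSOTf, 2,6-lutidine, CH2Cl2, −78 → 0 °C
Reagents that add atoms: tert-butyldimethylsilyl triflate, CC(C)(C)[Si](C)(C)OS(=O)(=O)C(F)(F)F
Why: Silylation of the hindered secondary C11 hydroxyl with the silyl triflate should be fast and gives an O11 protecting group that survives the oxidative PMB removal planned for O15.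

Step 11
Reactants: 17 methyl (8R,9S,10E,12S)-8-[(tert-butyldimethylsilyl)oxy]-9-ethenyl-12-[(4-methoxybenzyl)oxy]heptadec-10-en-5-ynoate
Product: 19 bicyclo[3.3.0]oct-1-en-3-one (8R,11R,12R,15S) with enone C9=C5–C6(=O), C5 carrying (CH2)3CO2Me, C11 carrying OTBS and C12 carrying the (1E,3S)-3-(PMB-oxy)oct-1-enyl chain, via alkyne–hexacarbonyldicobalt complex 18 (not isolated)
Conditions: Co2(CO)8 (1.1 equiv), CH2Cl2, rt; then 4-methylmorpholine N-oxide (excess), CH2Cl2, 0 °C → rt
Reagents that add atoms: dicobalt octacarbonyl (source of the C6 carbonyl), O=C=[Co](=C=O)(=C=O)(=C=O)[Co](=C=O)(=C=O)(=C=O)=C=O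
Why: Co2(CO)8 complexes the C5≡C9 alkyne, oxidative removal of a CO ligand by the N-oxide opens a site for the tethered C8=C7 vinyl group, which inserts into the Co–C9 bond (C8–C9), CO then inserts into the Co–C7 bond (C6–C7) and reductive elimination forms C5–C6; the closest known reaction type is the intramolecular Pauson–Khand reaction of 1,6-enynes to bicyclo[3.3.0]oct-1-en-3-ones. Ring A (C8–C9–C10–C11–C12) closes by 5-exo insertion of the vinyl group across the three-atom tether C10–C11–C12, and ring B (C5–C6–C7–C8–C9) closes by migratory CO insertion and reductive elimination at cobalt. The only new stereocentre, C8, is controlled by the allylic C12 centre: in the insertion transition state the tether adopts an envelope in which the octenyl branch on C12 and the trans C11 silyloxy group are both pseudo-equatorial and point away from the cobalt cluster, so H-8 should end cis to the C12 branch, that is C7 trans to C13 (8R). The step needs chemoselectivity for the vinyl group over the C13=C14 alkene, and this is secured because a monosubstituted alkene coordinates and inserts far more readily than an E-disubstituted alkene flanked by two branched carbons, while the regiochemistry (alkyne substituent alpha to the new carbonyl) is fixed by the tether. The methyl ester, the PMB ether and the silyl ether are spectators under these mild promoter conditions. Any C8 epimer is not lost, because C8 becomes alpha to the C9 ketone after ring B is opened and can be equilibrated to the trans-8,12 arrangement.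

Step 12
Reactants: 19 Pauson–Khand enone
Product: 20 5,9-epoxy ketone of 19 (epoxide oxygen cis to H-8, cis-fused)
Conditions: t-BuOOH, benzyltrimethylammonium hydroxide (cat.), THF, 0 °C → rt
Reagents that add atoms: tert-butyl hydroperoxide, CC(C)(C)OO
Why: Weitz–Scheffer nucleophilic epoxidation attacks only the electron-poor C9=C5 enone (C13=C14 is inert to peroxide anion), oxygen should enter cis to H-8 to keep the bicycle cis-fused, and the two new stereocentres at C5 and C9 are destroyed in the next step.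

Step 13
Reactants: 20 5,9-epoxy ketone
Product: 22 methyl (8R,11R,12R,13E,15S)-11-[(tert-butyldimethylsilyl)oxy]-15-[(4-methoxybenzyl)oxy]-9-oxoprost-13-en-5-ynoate, via epoxy tosylhydrazone 21 (not isolated)
Conditions: TsNHNH2, AcOH/CH2Cl2, −20 °C → rt
Reagents that add atoms: none
Why: Eschenmoser–Tanabe fragmentation: the C6 tosylhydrazone opens the epoxide at C5 to an azoalkene alkoxide, and collapse of the C9 alkoxide cleaves C5–C9 with loss of N2 and sulfinate, leaving the C9 ketone in ring A and the C5≡C6 alkyne, as established for fused cyclopentenone epoxides, with C8, C11, C12 and C15 untouched.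

Step 14
Reactants: 22 5,6-didehydro-PGE2 methyl ester 11-TBS 15-PMB ether
Product: 23 methyl (5Z,8R,11R,12R,13E,15S)-11-[(tert-butyldimethylsilyl)oxy]-15-[(4-methoxybenzyl)oxy]-9-oxoprosta-5,13-dienoate
Conditions: H2 (1 atm), Pd/CaCO3 poisoned with Pb(OAc)2, quinoline, EtOAc, rt
Reagents that add atoms: none
Why: Lindlar semihydrogenation adds hydrogen syn to the internal alkyne and should give the (Z)-C5=C6 alkene without reducing the E-alkene or the ketone.

Step 15
Reactants: 23 PGE2 methyl ester 11-TBS 15-PMB ether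
Product: 24 methyl (5Z,8R,11R,12R,13E,15S)-11-[(tert-butyldimethylsilyl)oxy]-15-hydroxy-9-oxoprosta-5,13-dienoate
Conditions: DDQ, CH2Cl2/aq. NaH2PO4–Na2HPO4 buffer (pH 7), 0 °C
Reagents that add atoms: none
Why: Oxidative cleavage of the electron-rich PMB ether by DDQ under buffered conditions should free O15 alone, the silyl ether, ester, ketone and both alkenes being inert.

Step 16
Reactants: 24 PGE2 methyl ester 11-TBS ether
Product: 25 (5Z,8R,11R,12R,13E,15S)-11-[(tert-butyldimethylsilyl)oxy]-15-hydroxy-9-oxoprosta-5,13-dienoic acid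
Conditions: Me3SnOH, 1,2-dichloroethane, 70 °C; dilute HCl wash
Reagents that add atoms: trimethyltin hydroxide, C[Sn](C)(C)O
Why: Trimethyltin hydroxide cleaves methyl esters under nearly neutral conditions, so the acid should be freed without E1cB loss of the C11 silyloxy group from the beta-silyloxy ketone.

Step 17
Reactants: 25 seco acid
Product: 27 PGE2 1,15-lactone 11-TBS ether, via 2-pyridyl thioester 26 (not isolated)
Conditions: 2,2'-dipyridyl disulfide, PPh3, toluene, rt; then slow addition into toluene at reflux (high dilution)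
Reagents that add atoms: none
Why: Corey–Nicolaou double-activation macrolactonization is base-free, which suits the beta-silyloxy ketone, and O15 is the only free hydroxyl, so the 13-membered C1–O15 lactone should close with retention at C15.

Step 18
Reactants: 27 PGE2 1,15-lactone 11-TBS ether
Product: 28 PGE2 1,15-lactone
Conditions: HF·pyridine, pyridine/THF, 0 °C
Reagents that add atoms: none
Why: Buffered fluoride in acidic medium removes the secondary silyl ether without the base-induced dehydration of the beta-hydroxy ketone that basic fluoride sources can cause.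

Step 19
Reactants: 28 PGE2 1,15-lactone
Product: 29 PGE2 1,15-lactone 11-acetate (target)
Conditions: Ac2O, pyridine, 0 °C → rt
Reagents that add atoms: acetic anhydride, CC(=O)OC(C)=O
Why: Acylation of the only free hydroxyl (O11) with acetic anhydride in pyridine, without a stronger base, should give the acetate before elimination to the C10=C11 enone can compete.

**Compound list**

1 | (S)-oct-1-yn-3-ol | CCCCC[C@H](O)C#C | starting material
2 | (S)-3-[(4-methoxybenzyl)oxy]oct-1-yne | CCCCC[C@H](OCc1ccc(OC)cc1)C#C | intermediate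
3 | chlorobis(cyclopentadienyl)[(1E,3S)-3-[(4-methoxybenzyl)oxy]oct-1-en-1-yl]zirconium (not isolated) | CCCCC[C@H](OCc1ccc(OC)cc1)/C=C/[Zr](Cl)(C1C=CC=C1)C1C=CC=C1 | intermediate
4 | (S,E)-1-iodo-3-[(4-methoxybenzyl)oxy]oct-1-ene | CCCCC[C@H](OCc1ccc(OC)cc1)/C=C/I | intermediate
5 | prop-2-yn-1-ol (propargyl alcohol) | OCC#C | starting material
6 | (4E,6S)-6-[(4-methoxybenzyl)oxy]undec-4-en-2-yn-1-ol | CCCCC[C@H](OCc1ccc(OC)cc1)/C=C/C#CCO | intermediate
7 | (2E,4E,6S)-6-[(4-methoxybenzyl)oxy]undeca-2,4-dien-1-ol | CCCCC[C@H](OCc1ccc(OC)cc1)/C=C/C=C/CO | intermediate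
8 | [(2R,3R)-3-[(1E,3S)-3-[(4-methoxybenzyl)oxy]oct-1-en-1-yl]oxiran-2-yl]methanol | CCCCC[C@H](OCc1ccc(OC)cc1)/C=C/[C@H]1O[C@@H]1CO | intermediate
9 | ethynyltrimethylsilane | C#C[Si](C)(C)C | starting material
10 | (2S,3R,4E,6S)-6-[(4-methoxybenzyl)oxy]-3-[(trimethylsilyl)ethynyl]undec-4-ene-1,2-diol | CCCCC[C@H](OCc1ccc(OC)cc1)/C=C/[C@H](C#C[Si](C)(C)C)[C@H](O)CO | intermediate
11 | 1-O-(p-toluenesulfonyl) derivative of 10 (not isolated) | CCCCC[C@H](OCc1ccc(OC)cc1)/C=C/[C@H](C#C[Si](C)(C)C)[C@H](O)COS(=O)(=O)c1ccc(C)cc1 | intermediate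
12 | (S)-2-[(3R,4E,6S)-6-[(4-methoxybenzyl)oxy]undec-4-en-1-yn-3-yl]oxirane | CCCCC[C@H](OCc1ccc(OC)cc1)/C=C/[C@H](C#C)[C@H]1CO1 | intermediate
13 | (S)-2-[(3S,4E,6S)-6-[(4-methoxybenzyl)oxy]undeca-1,4-dien-3-yl]oxirane | CCCCC[C@H](OCc1ccc(OC)cc1)/C=C/[C@H](C=C)[C@H]1CO1 | intermediate
14 | hex-5-ynoic acid | C#CCCCC(=O)O | starting material
15 | (8R,9S,10E,12S)-9-ethenyl-8-hydroxy-12-[(4-methoxybenzyl)oxy]heptadec-10-en-5-ynoic acid (not isolated) | CCCCC[C@H](OCc1ccc(OC)cc1)/C=C/[C@H](C=C)[C@H](O)CC#CCCCC(=O)O | intermediate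
16 | methyl (8R,9S,10E,12S)-9-ethenyl-8-hydroxy-12-[(4-methoxybenzyl)oxy]heptadec-10-en-5-ynoate | CCCCC[C@H](OCc1ccc(OC)cc1)/C=C/[C@H](C=C)[C@H](O)CC#CCCCC(=O)OC | intermediate
17 | methyl (8R,9S,10E,12S)-8-[(tert-butyldimethylsilyl)oxy]-9-ethenyl-12-[(4-methoxybenzyl)oxy]heptadec-10-en-5-ynoate (Pauson–Khand precursor) | CCCCC[C@H](OCc1ccc(OC)cc1)/C=C/[C@H](C=C)[C@H](O[Si](C)(C)C(C)(C)C)CC#CCCCC(=O)OC | intermediate
18 | hexacarbonyldicobalt complex of the C5≡C9 alkyne of 17 (not isolated) | CCCCC[C@H](OCc1ccc(OC)cc1)/C=C/[C@H](C=C)[C@H](O[Si](C)(C)C(C)(C)C)CC12C3(CCCC(=O)OC)[Co]1(=C=O)(=C=O)(=C=O)[Co]23(=C=O)(=C=O)=C=O | intermediate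
19 | methyl 4-[(3aR,4R,5R)-5-[(tert-butyldimethylsilyl)oxy]-4-[(1E,3S)-3-[(4-methoxybenzyl)oxy]oct-1-en-1-yl]-2-oxo-2,3,3a,4,5,6-hexahydropentalen-1-yl]butanoate (Pauson–Khand product; prostanoid 8R,11R,12R,15S) | CCCCC[C@H](OCc1ccc(OC)cc1)/C=C/[C@H]1[C@H](O[Si](C)(C)C(C)(C)C)CC2=C(CCCC(=O)OC)C(=O)C[C@H]12 | intermediate
20 | 5,9-epoxide of 19, oxygen cis to H-8 | CCCCC[C@H](OCc1ccc(OC)cc1)/C=C/[C@H]1[C@H](O[Si](C)(C)C(C)(C)C)C[C@]23O[C@@]2(CCCC(=O)OC)C(=O)C[C@H]13 | intermediate
21 | C6 p-toluenesulfonylhydrazone of 20 (not isolated) | CCCCC[C@H](OCc1ccc(OC)cc1)/C=C/[C@H]1[C@H](O[Si](C)(C)C(C)(C)C)C[C@]23O[C@@]2(CCCC(=O)OC)C(=NNS(=O)(=O)c4ccc(C)cc4)C[C@H]13 | intermediate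
22 | methyl (8R,11R,12R,13E,15S)-11-[(tert-butyldimethylsilyl)oxy]-15-[(4-methoxybenzyl)oxy]-9-oxoprost-13-en-5-ynoate | CCCCC[C@H](OCc1ccc(OC)cc1)/C=C/[C@H]1[C@H](O[Si](C)(C)C(C)(C)C)CC(=O)[C@@H]1CC#CCCCC(=O)OC | intermediate
23 | methyl (5Z,8R,11R,12R,13E,15S)-11-[(tert-butyldimethylsilyl)oxy]-15-[(4-methoxybenzyl)oxy]-9-oxoprosta-5,13-dienoate | CCCCC[C@H](OCc1ccc(OC)cc1)/C=C/[C@H]1[C@H](O[Si](C)(C)C(C)(C)C)CC(=O)[C@@H]1C/C=C\CCCC(=O)OC | intermediate
24 | methyl (5Z,8R,11R,12R,13E,15S)-11-[(tert-butyldimethylsilyl)oxy]-15-hydroxy-9-oxoprosta-5,13-dienoate | CCCCC[C@H](O)/C=C/[C@H]1[C@H](O[Si](C)(C)C(C)(C)C)CC(=O)[C@@H]1C/C=C\CCCC(=O)OC | intermediate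
25 | (5Z,8R,11R,12R,13E,15S)-11-[(tert-butyldimethylsilyl)oxy]-15-hydroxy-9-oxoprosta-5,13-dienoic acid | CCCCC[C@H](O)/C=C/[C@H]1[C@H](O[Si](C)(C)C(C)(C)C)CC(=O)[C@@H]1C/C=C\CCCC(=O)O | intermediate
26 | S-(pyridin-2-yl) thioester of 25 (not isolated) | CCCCC[C@H](O)/C=C/[C@H]1[C@H](O[Si](C)(C)C(C)(C)C)CC(=O)[C@@H]1C/C=C\CCCC(=O)Sc1ccccn1 | intermediate
27 | PGE2 1,15-lactone 11-(tert-butyldimethylsilyl) ether | CCCCC[C@H]1/C=C/[C@H]2[C@H](O[Si](C)(C)C(C)(C)C)CC(=O)[C@@H]2C/C=C\CCCC(=O)O1 | intermediate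
28 | PGE2 1,15-lactone | CCCCC[C@H]1/C=C/[C@H]2[C@H](O)CC(=O)[C@@H]2C/C=C\CCCC(=O)O1 | intermediate
29 | PGE2 1,15-lactone 11-acetate (CNP0241847.1) | CCCCC[C@H]1/C=C/[C@H]2[C@H](OC(C)=O)CC(=O)[C@@H]2C/C=C\CCCC(=O)O1 | target

**Step count and risks**

Total step count: 19. Longest linear sequence: 19 steps, from 1 to 29.

Steps most likely to fail:

1. Step 11 (key step). The vinyl group may insert on the wrong face, or insertion may be slowed by competing coordination of the C13=C14 alkene, so that the C8 epimer forms in quantity. Fallback, setting out from 17: the cyclization is run unchanged and the C8-epimeric enone F1 is carried on instead of being discarded. It is epoxidised (t-BuOOH, benzyltrimethylammonium hydroxide) to the epimeric epoxy ketone F2, condensed with TsNHNH2 to the epimeric epoxy tosylhydrazone F3 (not isolated) and fragmented to the 8-epi alkynone F4. Because C8 is then alpha to the C9 ketone, F4 is equilibrated with KOAc in MeOH at rt to the more stable trans-8,12 isomer, which is 22. Stereocontrol at C8 thus moves from the kinetic cyclization to a thermodynamic epimerization.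

2. Step 13. Hydrazone formation at the hindered C6 carbonyl may be slow, and the acid medium may open the epoxide before fragmentation occurs. Fallback, setting out from 20: condensation with 1-amino-trans-2,3-diphenylaziridine (CH2Cl2, rt, no acid) gives the N-aziridinyl imine F5 (racemic reagent, one diastereomer drawn). Thermolysis of F5 in toluene at reflux fragments it by loss of stilbene and nitrogen in a neutral, sulfinate-free pathway and returns to 22.

3. Step 6. The aluminium Lewis acid may ionise the vinyl epoxide, which would divert the alkynyl group to C14 (SN2′ attack) or erode the configuration at C12. Fallback, setting out from 8: the primary hydroxyl is silylated (TBSCl, imidazole, CH2Cl2) to the epoxy silyl ether F6. F6 is opened with Me3SiC≡CLi and BF3·OEt2 in THF at −78 °C; regiocontrol then comes from allylic activation of C12 and inductive deactivation of C11 by the C10 oxygen, not from an aluminium alkoxide, and the attack is an intermolecular SN2 with inversion, giving the secondary alcohol F7. Selective removal of the primary silyl ether (camphorsulfonic acid, MeOH, 0 °C; the alkynylsilane is stable to acid) returns to diol 10.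

**Further compounds**

F1 | step 11 | C8 epimer of enone 19 (8S) | CCCCC[C@H](OCc1ccc(OC)cc1)/C=C/[C@H]1[C@H](O[Si](C)(C)C(C)(C)C)CC2=C(CCCC(=O)OC)C(=O)C[C@@H]12
F2 | step 11 | 5,9-epoxide of F1, oxygen cis to H-8 | CCCCC[C@H](OCc1ccc(OC)cc1)/C=C/[C@H]1[C@H](O[Si](C)(C)C(C)(C)C)C[C@@]23O[C@]2(CCCC(=O)OC)C(=O)C[C@@H]13
F3 | step 11 | C6 p-toluenesulfonylhydrazone of F2 (not isolated) | CCCCC[C@H](OCc1ccc(OC)cc1)/C=C/[C@H]1[C@H](O[Si](C)(C)C(C)(C)C)C[C@@]23O[C@]2(CCCC(=O)OC)C(=NNS(=O)(=O)c4ccc(C)cc4)C[C@@H]13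
F4 | step 11 | C8 epimer of alkynone 22 | CCCCC[C@H](OCc1ccc(OC)cc1)/C=C/[C@H]1[C@H](O[Si](C)(C)C(C)(C)C)CC(=O)[C@H]1CC#CCCCC(=O)OC
F5 | step 13 | N-(trans-2,3-diphenylaziridin-1-yl)imine of 20 at C6 | CCCCC[C@H](OCc1ccc(OC)cc1)/C=C/[C@H]1[C@H](O[Si](C)(C)C(C)(C)C)C[C@]23O[C@@]2(CCCC(=O)OC)C(=NN4[C@@H](c5ccccc5)[C@@H]4c6ccccc6)C[C@H]13
F6 | step 6 | tert-butyldimethylsilyl ether of epoxy alcohol 8 | CCCCC[C@H](OCc1ccc(OC)cc1)/C=C/[C@H]1O[C@@H]1CO[Si](C)(C)C(C)(C)C
F7 | step 6 | 1-O-(tert-butyldimethylsilyl) ether of diol 10 | CCCCC[C@H](OCc1ccc(OC)cc1)/C=C/[C@H](C#C[Si](C)(C)C)[C@H](O)CO[Si](C)(C)C(C)(C)C
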